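All runs stem from a simulated flask with made-up constants; the scatter is artificial.

- 5 questions are asked of 4 flasks, and one count of turnovers serves them: how many lives of the second end groups fit into the addition.

| flask | first end groups | second end groups | temperature | remark | time |
|---|---|---|---|---|---|
| red | 10 mM | 1.05 equiv | 65 °C | run made earlier |  |
| ochre | 5 mM | 1.05 equiv | 80 °C | run made earlier |  |
| violet | 7.5 mM | 1.05 equiv | 65 °C | run made earlier |  |
| north-west | 10 mM | 1.05 equiv | 80 °C | everything together at the start | 12 h |
| north | 10 mM | 1.05 equiv (fed, over 8.0 h) | 80 °C | all else is in the flask from the start; the feed brings no volume worth counting | 12 h |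
| west | 10 mM | 1.05 equiv (fed, over 8.0 h) |  | the addition at 60 °C, then warmed to 80 °C; the feed brings no volume worth counting | 12 h |
| south | 10 mM (fed, over 8.0 h) | 1.05 equiv | 80 °C | all else is in the flask from the start; the feed brings no volume worth counting | 12 h |

- red (time / h: links / %, first end groups / %): 1.00: 12.4, 85.5; 2.00: 24.3, 76.9; 4.00: 37.0, 62.4; 8.00: 41.8, 52.5; 15.0: 43.4, 43.0
- ochre (time / h: links / %, first end groups / %): 0.833: 15.2, 86.6; 2.50: 26.3, 72.5; 4.00: 29.1, 65.2; 6.00: 32.7, 62.0; 10.0: 32.1, 59.1
- violet (time / h: links / %, first end groups / %): 2.00: 20.7, 81.0; 3.00: 25.1, 72.9; 5.00: 32.7, 65.0; 10.0: 41.2, 51.3; 20.0: 43.4, 44.5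

(scatter of a reading: 1 percentage point)



* which flask leads in amount of links, in percent of the first end groups charged ("all alike" within 1.5 percentage points) (north-west / north / west / south / all alike)
* how much links is there at the end, in percent of the first end groups charged: north-west
* how much links is there at the end, in percent of the first end groups charged: north
* how much links is there at the end, in percent of the first end groups charged: west
* how much links is there at the end, in percent of the first end groups charged: south

- The first time is a life of the second end groups, read from a stall. The ochre run reaches 15.2% of links after 0.833 h and stands at 32.1% after 10.0 h, so at its first pace it fills in 1.76 h. The red run, read the same way, gives 3.50 h at 65 °C.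
- The second time is the addition, 8.0 h. Their ratio is 4.55 at 80 °C and 2.29 at 65 °C: the turnover number, lives of second end groups per addition. Both are readings with their scatter, and the ochre run held half of the charge of the new flasks.
- In north the number is greater than one, so c(second end groups) should stand near 22.0% of the charge during the feed. Second end groups are then the limiting reagent of the moment, and north should beat north-west.
- In south the second end groups stand from the start and pass through the same 4.55 lives while first end groups trickle in, so south should come last.
- West turns over less than north even at 65 °C, which is warmer than its 60 °C, so more second end groups should reach the warming. This reckoning commits to an order: west, north, north-west, south.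
- The forecast names west and gives 32.5%, 31%, 37% and 24% for north-west, north, west and south, with south “first end groups starved while links accumulate”.
- The simulation has west in the lead, with 36.5% in north-west, 39.8% in north, 44.6% in west and 23.1% in south.

    first end groups + second end groups ⇌ links + by-product (K = 1.60, k = 0.0110 /M/s, Ea = 61.0 kJ/mol, ΔH = 27.0 kJ/mol)
    second end groups → decomposed reagent (k = 6.90 × 10⁻⁵ /s, Ea = 120 kJ/mol)
    first end groups + by-product → side product (k = 0.00370 /M/s, Ea = 73.0 kJ/mol)
    (constants at 80 °C)

- In north at 6.00 h, second end groups stand at 23.8% of their charge, against the reckoned 22.0%. For a flask like south kept at 65 °C, the reckoned count is 2.29 turnovers per addition against 4.55 at 80 °C, both read off stalls and not the flasks' own. Read as a life, 3.50 h leaves 3.24% of the second end groups after 12 h, and that flask stands far above this figure. At 12.0 h that flask keeps 32.5% of its second end groups where south keeps 2.02%, and it holds 38.9% of links against 23.1% in south.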